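The route rests on cutting the γ-ylidene butenolide at C4–C5 and O1–C5. In one flask a Pd(PPh3)4/CuI-mediated alkynylation of a free-triol (Z)-β-iodo dienoic acid with a terminal tetraenediyne alcohol forms C4–C5, after which the carboxylate closes onto the new alkyne (5-exo-dig). This gives the Z-ylidene furanone and joins the C14 and C23 halves with no later deprotection. The step exploits that furanone C5, the ring carbon bound to O1, C4 and the exocyclic methine, is at alkyne oxidation level and sits cis to the C2 carboxyl across C3=C4. Both carbocycles derive from actinol through one enol triflate.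

Key step: step 22

Remark on the chemistry: carbocycle positions are discussed with carotenoid locants (C1 gem-dimethyl carbon, C3 carbinol, C5 methyl-bearing carbon, C6 chain-bearing carbon) and the furanone as O1, C2(=O), C3, C4, C5; actinol, the E enynol and propargyl alcohol are taken as commercial, isomerically pure materials.

Step 1
Reactants: 1 (4R,6R)-4-hydroxy-2,2,6-trimethylcyclohexan-1-one (actinol)
Product: 2 (4R,6R)-4-(tert-butyldimethylsilyloxy)-2,2,6-trimethylcyclohexan-1-one
Conditions: TBSCl, imidazole, DMF, rt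
Reagents that add atoms: tert-butyldimethylsilyl chloride, CC(C)(C)[Si](C)(C)Cl
Why: Silyl ether formation at the unhindered secondary hydroxyl (silyl chloride/imidazole) should be clean and leaves both stereocentres untouched, this carbinol being the future C3 and C3' of the target.

Step 2
Reactants: 2 (4R,6R)-4-(tert-butyldimethylsilyloxy)-2,2,6-trimethylcyclohexan-1-one
Product: 4 (R)-4-(tert-butyldimethylsilyloxy)-2,6,6-trimethylcyclohex-1-en-1-yl trifluoromethanesulfonate, via lithium enolate 3 (not isolated)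
Conditions: LiN(iPr)2, THF, −78 °C; PhNTf2, −78 → 0 °C
Reagents that add atoms: N-phenylbis(trifluoromethanesulfonimide), O=S(=O)(N(c1ccccc1)S(=O)(=O)C(F)(F)F)C(F)(F)F
Why: Because one α-carbon is quaternary the ketone can enolise only toward the methine carbon, and O-sulfonylation of that lithium enolate (enol triflate formation) should give the tetrasubstituted enol triflate, erasing the methine stereocentre while the silyloxy carbon is unaffected.

Step 3
Reactants: 4 (R)-4-(tert-butyldimethylsilyloxy)-2,6,6-trimethylcyclohex-1-en-1-yl trifluoromethanesulfonate; 5 (E)-3-methylpent-2-en-4-yn-1-ol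
Product: 6 (E)-5-[(R)-4-(tert-butyldimethylsilyloxy)-2,6,6-trimethylcyclohex-1-en-1-yl]-3-methylpent-2-en-4-yn-1-ol
Conditions: Pd(PPh3)4 (5 mol%), CuI (10 mol%), iPr2NH, THF, 50 °C
Reagents that add atoms: none
Why: Sonogashira coupling of an enol triflate with a terminal alkyne should join ring and side chain at the hindered sp2 carbon, with the E geometry of the bought enynol carried over and the free primary hydroxyl tolerated.

Step 4
Reactants: 6 (E)-5-[(R)-4-(tert-butyldimethylsilyloxy)-2,6,6-trimethylcyclohex-1-en-1-yl]-3-methylpent-2-en-4-yn-1-ol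
Product: 7 (E)-5-[(R)-4-(tert-butyldimethylsilyloxy)-2,6,6-trimethylcyclohex-1-en-1-yl]-3-methylpent-2-en-4-ynal
Conditions: MnO2, CH2Cl2, rt
Reagents that add atoms: none
Why: MnO2 oxidises only the allylic primary alcohol (allylic oxidation), so the enal should form without touching the silyl ether, the alkyne or the E double bond.

Step 5
Reactants: 7 (E)-5-[(R)-4-(tert-butyldimethylsilyloxy)-2,6,6-trimethylcyclohex-1-en-1-yl]-3-methylpent-2-en-4-ynal
Product: 8 tert-butyl({(R)-4-[(3E,5E)-6-iodo-3-methylhexa-3,5-dien-1-yn-1-yl]-3,5,5-trimethylcyclohex-3-en-1-yl}oxy)dimethylsilane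
Conditions: CrCl2, CHI3, THF, 0 °C → rt, dark
Reagents that add atoms: iodoform, IC(I)I
Why: In the Takai iodo-olefination the geminal dichromium carbenoid made from CHI3 and CrCl2 adds to the aldehyde and eliminates anti, which should give the E vinyl iodide under conditions that leave the silyl ether and the enyne alone.

Step 6
Reactants: 5 (E)-3-methylpent-2-en-4-yn-1-ol
Product: 11 (E)-3-methyl-5-(trimethylsilyl)pent-2-en-4-yn-1-ol, via dilithium salt 9 (not isolated), via O,C-bis(trimethylsilyl) ether 10 (not isolated)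
Conditions: n-BuLi (2.1 equiv), THF, −78 °C; TMSCl (2.2 equiv), −78 → 0 °C; 1 M aq. HCl work-up
Reagents that add atoms: chlorotrimethylsilane, C[Si](C)(C)Cl
Why: Double deprotonation (O–H and alkyne C–H), silylation at both anionic sites and hydrolysis of the labile O–Si bond on acidic work-up is the standard C-silyl protection of a terminal alkyne, which keeps this alkyne out of the chromium and palladium steps that follow.

Step 7
Reactants: 11 (E)-3-methyl-5-(trimethylsilyl)pent-2-en-4-yn-1-ol
Product: 12 (E)-3-methyl-5-(trimethylsilyl)pent-2-en-4-ynal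
Conditions: MnO2, CH2Cl2, rt
Reagents that add atoms: none
Why: Allylic oxidation with MnO2 should stop cleanly at the conjugated aldehyde and preserve the E alkene and the silyl alkyne.

Step 8
Reactants: 12 (E)-3-methyl-5-(trimethylsilyl)pent-2-en-4-ynal
Product: 13 4,4,5,5-tetramethyl-2-[(1E,3E)-4-methyl-6-(trimethylsilyl)hexa-1,3-dien-5-yn-1-yl]-1,3,2-dioxaborolane
Conditions: CrCl2, LiI, Cl2CHBpin, THF, rt
Reagents that add atoms: 2-(dichloromethyl)-4,4,5,5-tetramethyl-1,3,2-dioxaborolane, ClC(Cl)B1OC(C)(C)C(C)(C)O1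
Why: Takai–Utimoto boryl-olefination (the dichromium reagent derived from the dichloromethylboronate) should convert the enal into the E alkenylboronate by the same anti-elimination logic as in step 5, the pinacol ester and the silyl alkyne being inert to CrCl2.

Step 9
Reactants: 8 tert-butyl({(R)-4-[(3E,5E)-6-iodo-3-methylhexa-3,5-dien-1-yn-1-yl]-3,5,5-trimethylcyclohex-3-en-1-yl}oxy)dimethylsilane; 13 4,4,5,5-tetramethyl-2-[(1E,3E)-4-methyl-6-(trimethylsilyl)hexa-1,3-dien-5-yn-1-yl]-1,3,2-dioxaborolane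
Product: 14 tert-butyl({(R)-4-[(3E,5E,7E,9E)-3,10-dimethyl-12-(trimethylsilyl)dodeca-3,5,7,9-tetraene-1,11-diyn-1-yl]-3,5,5-trimethylcyclohex-3-en-1-yl}oxy)dimethylsilane
Conditions: Pd(PPh3)4 (5 mol%), TlOEt, THF/H2O 3:1, rt, dark
Reagents that add atoms: none
Why: Suzuki–Miyaura coupling of an alkenyl iodide with an alkenylboronate proceeds with retention at both sp2 carbons, and TlOEt-accelerated transmetalation at room temperature should assemble the all-E tetraene without thermal isomerisation.

Step 10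
Reactants: 14 tert-butyl({(R)-4-[(3E,5E,7E,9E)-3,10-dimethyl-12-(trimethylsilyl)dodeca-3,5,7,9-tetraene-1,11-diyn-1-yl]-3,5,5-trimethylcyclohex-3-en-1-yl}oxy)dimethylsilane
Product: 15 (R)-4-[(3E,5E,7E,9E)-3,10-dimethyldodeca-3,5,7,9-tetraene-1,11-diyn-1-yl]-3,5,5-trimethylcyclohex-3-en-1-ol
Conditions: Bu4NF, THF, 0 °C → rt, dark
Reagents that add atoms: none
Why: Fluoride-induced desilylation cleaves the alkynyl C–Si bond and the secondary silyl ether in the same operation, so one step should release both the terminal alkyne and the carbinol of the acetylenic half.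

Step 11
Reactants: 4 (R)-4-(tert-butyldimethylsilyloxy)-2,6,6-trimethylcyclohex-1-en-1-yl trifluoromethanesulfonate
Product: 16 methyl (R)-4-(tert-butyldimethylsilyloxy)-2,6,6-trimethylcyclohex-1-ene-1-carboxylate
Conditions: Pd(OAc)2 (5 mol%), PPh3 (10 mol%), CO (1 atm), Et3N, MeOH/DMF, 60 °C
Reagents that add atoms: carbon monoxide, [C-]#[O+]; methanol, CO
Why: Palladium-catalysed methoxycarbonylation of the enol triflate (oxidative addition, CO insertion, methanolysis of the acylpalladium) should install the one-carbon unit that becomes C7 of the triol half.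

Step 12
Reactants: 16 methyl (R)-4-(tert-butyldimethylsilyloxy)-2,6,6-trimethylcyclohex-1-ene-1-carboxylate
Product: 17 [(R)-4-(tert-butyldimethylsilyloxy)-2,6,6-trimethylcyclohex-1-en-1-yl]methanol
Conditions: iBu2AlH, CH2Cl2, −78 → 0 °C; aq. potassium sodium tartrate work-up
Reagents that add atoms: none
Why: iBu2AlH reduces the conjugated ester by two hydride deliveries to the primary allylic alcohol (ester reduction) and attacks neither the silyl ether nor the tetrasubstituted alkene.

Step 13
Reactants: 17 [(R)-4-(tert-butyldimethylsilyloxy)-2,6,6-trimethylcyclohex-1-en-1-yl]methanol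
Product: 18 [(1S,4S,6S)-4-(tert-butyldimethylsilyloxy)-2,2,6-trimethyl-7-oxabicyclo[4.1.0]heptan-1-yl]methanol (epoxide oxygen cis to the silyloxy group)
Conditions: Ti(OiPr)4 (20 mol%), diethyl L-(+)-tartrate (25 mol%), t-BuOOH, 4 Å molecular sieves, CH2Cl2, −20 °C
Reagents that add atoms: tert-butyl hydroperoxide, CC(C)(C)OO
Why: In the Katsuki–Sharpless asymmetric epoxidation the titanium tartrate complex binds the allylic alkoxide and delivers the peroxide oxygen to one alkene face by reagent control; with L-(+)-tartrate (the sense that gives 2S epoxy alcohols from simple E allylic alcohols) this is the face carrying the C3 silyloxy group, so C5 and C6 should both be set with the epoxide oxygen cis to C3–O.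

Step 14
Reactants: 18 [(1S,4S,6S)-4-(tert-butyldimethylsilyloxy)-2,2,6-trimethyl-7-oxabicyclo[4.1.0]heptan-1-yl]methanol
Product: 19 (1S,2R,4S)-4-(tert-butyldimethylsilyloxy)-1-(hydroxymethyl)-2,6,6-trimethylcyclohexane-1,2-diol (1-OH cis to the silyloxy group; 2-OH trans to both)
Conditions: HClO4 (cat.), THF/H2O 4:1, 0 °C
Reagents that add atoms: water, O
Why: Acid-catalysed epoxide hydrolysis should proceed by backside attack of water at C5, the tertiary carbon remote from the electron-withdrawing hydroxymethyl group and the one whose opening is trans-diaxial with the silyloxy group equatorial (Fürst–Plattner), so C5 is inverted and the C6–O bond kept, giving the 5,6-trans diol with 6-OH cis to the C3 oxygen, while brief exposure to dilute acid at 0 °C should spare the secondary silyl ether.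

Step 15
Reactants: 19 (1S,2R,4S)-4-(tert-butyldimethylsilyloxy)-1-(hydroxymethyl)-2,6,6-trimethylcyclohexane-1,2-diol
Product: 20 (1R,2R,4S)-4-(tert-butyldimethylsilyloxy)-1,2-dihydroxy-2,6,6-trimethylcyclohexane-1-carbaldehyde
Conditions: SO3·pyridine, DMSO, iPr2NEt, CH2Cl2, 0 °C
Reagents that add atoms: none
Why: Parikh–Doering oxidation (activated DMSO) converts the only oxidisable hydroxyl, the primary one, into the aldehyde without cleaving the vicinal diols, the two tertiary hydroxyls and the silyl ether being inert and the fully substituted α-carbon ruling out epimerisation.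

Step 16
Reactants: 20 (1R,2R,4S)-4-(tert-butyldimethylsilyloxy)-1,2-dihydroxy-2,6,6-trimethylcyclohexane-1-carbaldehyde
Product: 21 (1R,2R,4S)-4-(tert-butyldimethylsilyloxy)-2,6,6-trimethyl-1,2-bis(trimethylsilyloxy)cyclohexane-1-carbaldehyde
Conditions: TMSOTf, 2,6-lutidine, CH2Cl2, −78 → 0 °C
Reagents that add atoms: trimethylsilyl trifluoromethanesulfonate, C[Si](C)(C)OS(=O)(=O)C(F)(F)F
Why: Silylation with a silyl triflate and a hindered pyridine base is forceful enough for the two axial tertiary hydroxyls, the small trimethylsilyl group being chosen because bulkier silyl groups would not reach the C6 hydroxyl flanked by two quaternary carbons, and the aldehyde cannot form a silyl enol ether since it has no α-hydrogen.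

Step 17
Reactants: 21 (1R,2R,4S)-4-(tert-butyldimethylsilyloxy)-2,6,6-trimethyl-1,2-bis(trimethylsilyloxy)cyclohexane-1-carbaldehyde
Product: 22 (1R,2R,4S)-4-(tert-butyldimethylsilyloxy)-1-[(E)-2-iodoethenyl]-2,6,6-trimethyl-1,2-bis(trimethylsilyloxy)cyclohexane
Conditions: CrCl2, CHI3, THF, 0 °C → rt, dark
Reagents that add atoms: iodoform, IC(I)I
Why: Takai iodo-olefination of the hindered, fully protected aldehyde should give the E vinyl iodide, the bulky quaternary substituent reinforcing the trans preference of the anti-elimination.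

Step 18
Reactants: 22 (1R,2R,4S)-4-(tert-butyldimethylsilyloxy)-1-[(E)-2-iodoethenyl]-2,6,6-trimethyl-1,2-bis(trimethylsilyloxy)cyclohexane; 23 prop-2-yn-1-ol (propargyl alcohol)
Product: 28 (2Z,3E)-4-[(1R,2R,4S)-4-(tert-butyldimethylsilyloxy)-2,6,6-trimethyl-1,2-bis(trimethylsilyloxy)cyclohexyl]-2-(iodomethylidene)but-3-en-1-ol, via alkenyllithium 24 (not isolated), via alkenylmagnesium bromide 25 (not isolated), via chloromagnesium propargyl alkoxide 26 (not isolated), via magnesium chelate 27 (not isolated)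
Conditions: 22, t-BuLi (2 equiv), Et2O, −78 °C; MgBr2·OEt2, −78 → −20 °C; added to 23/iPrMgCl (1 equiv, THF, −20 °C); CuI (15 mol%), −20 °C → rt; I2, −40 → 0 °C
Reagents that add atoms: iodine, II
Why: Iodine–lithium exchange with retention and transmetalation to magnesium give the E alkenylmagnesium bromide, which under CuI catalysis adds across the pre-formed magnesium alkoxide of propargyl alcohol with the alkenyl group at C2 and magnesium at C3 trans to it, held in a five-membered O–Mg–C chelate, so that iodinolysis with retention places iodine cis to the hydroxymethyl group (copper-catalysed anti-carbomagnesiation of a propargylic alcohol); pre-forming the alkoxide with iPrMgCl means none of the valuable alkenyl reagent is spent on the hydroxyl proton.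

Step 19
Reactants: 28 (2Z,3E)-4-[(1R,2R,4S)-4-(tert-butyldimethylsilyloxy)-2,6,6-trimethyl-1,2-bis(trimethylsilyloxy)cyclohexyl]-2-(iodomethylidene)but-3-en-1-ol
Product: 29 (2Z,3E)-4-[(1R,2R,4S)-4-(tert-butyldimethylsilyloxy)-2,6,6-trimethyl-1,2-bis(trimethylsilyloxy)cyclohexyl]-2-(iodomethylidene)but-3-enal
Conditions: MnO2, CH2Cl2, rt, dark
Reagents that add atoms: none
Why: Allylic oxidation with MnO2 touches only the free dienylic primary alcohol and is neutral enough to keep the Z iodoalkene and all three silyl ethers.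

Step 20
Reactants: 29 (2Z,3E)-4-[(1R,2R,4S)-4-(tert-butyldimethylsilyloxy)-2,6,6-trimethyl-1,2-bis(trimethylsilyloxy)cyclohexyl]-2-(iodomethylidene)but-3-enal
Product: 30 (2Z,3E)-4-[(1R,2R,4S)-4-(tert-butyldimethylsilyloxy)-2,6,6-trimethyl-1,2-bis(trimethylsilyloxy)cyclohexyl]-2-(iodomethylidene)but-3-enoic acid
Conditions: NaClO2, NaH2PO4, 2-methyl-2-butene, t-BuOH/H2O, 0 °C → rt
Reagents that add atoms: sodium chlorite, [Na+].[O-]Cl=O
Why: Pinnick oxidation (chlorous acid with 2-methyl-2-butene as hypochlorite scavenger) should convert the enal into the acid without affecting the iodoalkene or the diene, and any trimethylsilyl ether lost in the weakly acidic buffer is of no consequence because all silyl groups are removed in the next step.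

Step 21
Reactants: 30 (2Z,3E)-4-[(1R,2R,4S)-4-(tert-butyldimethylsilyloxy)-2,6,6-trimethyl-1,2-bis(trimethylsilyloxy)cyclohexyl]-2-(iodomethylidene)but-3-enoic acid
Product: 31 (2Z,3E)-2-(iodomethylidene)-4-[(1R,2R,4S)-1,2,4-trihydroxy-2,6,6-trimethylcyclohexyl]but-3-enoic acid
Conditions: HF·pyridine, pyridine, THF, 0 °C → rt
Reagents that add atoms: none
Why: Buffered fluoride desilylation removes the secondary tert-butyldimethylsilyl ether and both tertiary trimethylsilyl ethers under conditions to which the Z β-iodoacrylic acid and the tertiary allylic alcohol, deactivated by the electron-poor diene, should be inert, so the triol half is obtained with every hydroxyl free.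

Step 22
Reactants: 15 (R)-4-[(3E,5E,7E,9E)-3,10-dimethyldodeca-3,5,7,9-tetraene-1,11-diyn-1-yl]-3,5,5-trimethylcyclohex-3-en-1-ol; 31 (2Z,3E)-2-(iodomethylidene)-4-[(1R,2R,4S)-1,2,4-trihydroxy-2,6,6-trimethylcyclohexyl]but-3-enoic acid
Product: 33 target CNP0163979.1, via enynoic acid 32 (not isolated)
Conditions: Pd(PPh3)4 (5 mol%), CuI (10 mol%), Et3N, MeCN, rt, degassed, dark
Reagents that add atoms: none
Why: Zerovalent palladium from Pd(PPh3)4 inserts into the C–I bond of 31, the alkynylcopper formed from 15, CuI and Et3N transmetalates, and reductive elimination gives the (Z)-2-en-4-ynoic acid 32 with the iodoalkene geometry retained, so carboxylate and alkyne are cis across C3=C4. The carboxylate then adds anti to the metal-activated alkyne at its proximal carbon and protonolysis of the alkenyl–metal bond releases the butenolide; the closest known reaction type is the palladium/copper-catalysed tandem cross-coupling and lactonisation of (Z)-3-iodoalk-2-enoic acids with terminal alkynes (Sonogashira coupling followed by cycloisomerisation). The furanone ring, the only ring formed, closes in the 5-exo-dig mode through O1–C5. No stereocentre is created; the new stereogenic element is the exocyclic C5=CH double bond, whose Z geometry follows from anti addition of oxygen and hydrogen across the alkyne, while the E C7=C8 bond and the carbinol centres of both halves are spectators. The step needs 5-exo rather than 6-endo closure (pyranone), reaction at the terminal and not the internal alkyne, and no oxidative alkyne dimerisation; the preset cis carboxyl–alkyne relationship, the amine/CuI medium free of Brønsted or Lewis acid, and rigorous degassing should secure these.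

Compound list
1 | (4R,6R)-4-hydroxy-2,2,6-trimethylcyclohexan-1-one (actinol) | C[C@H]1C(=O)C(C)(C)C[C@H](O)C1 | starting material
2 | (4R,6R)-4-(tert-butyldimethylsilyloxy)-2,2,6-trimethylcyclohexan-1-one | C[C@H]1C(=O)C(C)(C)C[C@H](O[Si](C)(C)C(C)(C)C)C1 | intermediate
3 | lithium (R)-4-(tert-butyldimethylsilyloxy)-2,6,6-trimethylcyclohex-1-en-1-olate (not isolated) | CC1=C(O[Li])C(C)(C)C[C@H](O[Si](C)(C)C(C)(C)C)C1 | intermediate
4 | (R)-4-(tert-butyldimethylsilyloxy)-2,6,6-trimethylcyclohex-1-en-1-yl trifluoromethanesulfonate | CC1=C(OS(=O)(=O)C(F)(F)F)C(C)(C)C[C@H](O[Si](C)(C)C(C)(C)C)C1 | intermediate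
5 | (E)-3-methylpent-2-en-4-yn-1-ol | C#C/C(C)=C/CO | starting material
6 | (E)-5-[(R)-4-(tert-butyldimethylsilyloxy)-2,6,6-trimethylcyclohex-1-en-1-yl]-3-methylpent-2-en-4-yn-1-ol | CC1=C(C#C/C(C)=C/CO)C(C)(C)C[C@H](O[Si](C)(C)C(C)(C)C)C1 | intermediate
7 | (E)-5-[(R)-4-(tert-butyldimethylsilyloxy)-2,6,6-trimethylcyclohex-1-en-1-yl]-3-methylpent-2-en-4-ynal | CC1=C(C#C/C(C)=C/C=O)C(C)(C)C[C@H](O[Si](C)(C)C(C)(C)C)C1 | intermediate
8 | tert-butyl({(R)-4-[(3E,5E)-6-iodo-3-methylhexa-3,5-dien-1-yn-1-yl]-3,5,5-trimethylcyclohex-3-en-1-yl}oxy)dimethylsilane | CC1=C(C#C/C(C)=C/C=C/I)C(C)(C)C[C@H](O[Si](C)(C)C(C)(C)C)C1 | intermediate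
9 | dilithium salt of 5 (lithium alkoxide and lithium acetylide; not isolated) | [Li]C#C/C(C)=C/CO[Li] | intermediate
10 | (E)-trimethyl{[3-methyl-5-(trimethylsilyl)pent-2-en-4-yn-1-yl]oxy}silane (not isolated) | C[Si](C)(C)C#C/C(C)=C/CO[Si](C)(C)C | intermediate
11 | (E)-3-methyl-5-(trimethylsilyl)pent-2-en-4-yn-1-ol | C[Si](C)(C)C#C/C(C)=C/CO | intermediate
12 | (E)-3-methyl-5-(trimethylsilyl)pent-2-en-4-ynal | C[Si](C)(C)C#C/C(C)=C/C=O | intermediate
13 | 4,4,5,5-tetramethyl-2-[(1E,3E)-4-methyl-6-(trimethylsilyl)hexa-1,3-dien-5-yn-1-yl]-1,3,2-dioxaborolane | C[Si](C)(C)C#C/C(C)=C/C=C/B1OC(C)(C)C(C)(C)O1 | intermediate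
14 | tert-butyl({(R)-4-[(3E,5E,7E,9E)-3,10-dimethyl-12-(trimethylsilyl)dodeca-3,5,7,9-tetraene-1,11-diyn-1-yl]-3,5,5-trimethylcyclohex-3-en-1-yl}oxy)dimethylsilane | CC1=C(C#C/C(C)=C/C=C/C=C/C=C(C)/C#C[Si](C)(C)C)C(C)(C)C[C@H](O[Si](C)(C)C(C)(C)C)C1 | intermediate
15 | (R)-4-[(3E,5E,7E,9E)-3,10-dimethyldodeca-3,5,7,9-tetraene-1,11-diyn-1-yl]-3,5,5-trimethylcyclohex-3-en-1-ol | CC1=C(C#C/C(C)=C/C=C/C=C/C=C(C)/C#C)C(C)(C)C[C@H](O)C1 | intermediate
16 | methyl (R)-4-(tert-butyldimethylsilyloxy)-2,6,6-trimethylcyclohex-1-ene-1-carboxylate | CC1=C(C(=O)OC)C(C)(C)C[C@H](O[Si](C)(C)C(C)(C)C)C1 | intermediate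
17 | [(R)-4-(tert-butyldimethylsilyloxy)-2,6,6-trimethylcyclohex-1-en-1-yl]methanol | CC1=C(CO)C(C)(C)C[C@H](O[Si](C)(C)C(C)(C)C)C1 | intermediate
18 | [(1S,4S,6S)-4-(tert-butyldimethylsilyloxy)-2,2,6-trimethyl-7-oxabicyclo[4.1.0]heptan-1-yl]methanol (syn epoxide) | OC[C@@]1(O2)C(C)(C)C[C@H](O[Si](C)(C)C(C)(C)C)C[C@@]12C | intermediate
19 | (1S,2R,4S)-4-(tert-butyldimethylsilyloxy)-1-(hydroxymethyl)-2,6,6-trimethylcyclohexane-1,2-diol | OC[C@@]1(O)C(C)(C)C[C@H](O[Si](C)(C)C(C)(C)C)C[C@@]1(C)O | intermediate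
20 | (1R,2R,4S)-4-(tert-butyldimethylsilyloxy)-1,2-dihydroxy-2,6,6-trimethylcyclohexane-1-carbaldehyde | O=C[C@@]1(O)C(C)(C)C[C@H](O[Si](C)(C)C(C)(C)C)C[C@@]1(C)O | intermediate
21 | (1R,2R,4S)-4-(tert-butyldimethylsilyloxy)-2,6,6-trimethyl-1,2-bis(trimethylsilyloxy)cyclohexane-1-carbaldehyde | O=C[C@@]1(O[Si](C)(C)C)C(C)(C)C[C@H](O[Si](C)(C)C(C)(C)C)C[C@@]1(C)O[Si](C)(C)C | intermediate
22 | (1R,2R,4S)-4-(tert-butyldimethylsilyloxy)-1-[(E)-2-iodoethenyl]-2,6,6-trimethyl-1,2-bis(trimethylsilyloxy)cyclohexane | I/C=C/[C@@]1(O[Si](C)(C)C)C(C)(C)C[C@H](O[Si](C)(C)C(C)(C)C)C[C@@]1(C)O[Si](C)(C)C | intermediate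
23 | prop-2-yn-1-ol (propargyl alcohol) | C#CCO | starting material
24 | (E)-alkenyllithium from 22 (lithium in place of iodine; not isolated) | [Li]/C=C/[C@@]1(O[Si](C)(C)C)C(C)(C)C[C@H](O[Si](C)(C)C(C)(C)C)C[C@@]1(C)O[Si](C)(C)C | intermediate
25 | (E)-alkenylmagnesium bromide from 24 (not isolated) | Br[Mg]/C=C/[C@@]1(O[Si](C)(C)C)C(C)(C)C[C@H](O[Si](C)(C)C(C)(C)C)C[C@@]1(C)O[Si](C)(C)C | intermediate
26 | chloromagnesium prop-2-yn-1-olate (not isolated) | C#CCO[Mg]Cl | intermediate
27 | five-membered magnesium chelate, 2,5-dihydro-1,2-oxamagnesole carrying the (E)-alkenyl group on C4 (not isolated) | [Mg]1OCC(/C=C/[C@@]2(O[Si](C)(C)C)C(C)(C)C[C@H](O[Si](C)(C)C(C)(C)C)C[C@@]2(C)O[Si](C)(C)C)=C1 | intermediate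
28 | (2Z,3E)-4-[(1R,2R,4S)-4-(tert-butyldimethylsilyloxy)-2,6,6-trimethyl-1,2-bis(trimethylsilyloxy)cyclohexyl]-2-(iodomethylidene)but-3-en-1-ol | OC/C(=C\I)/C=C/[C@@]1(O[Si](C)(C)C)C(C)(C)C[C@H](O[Si](C)(C)C(C)(C)C)C[C@@]1(C)O[Si](C)(C)C | intermediate
29 | (2Z,3E)-4-[(1R,2R,4S)-4-(tert-butyldimethylsilyloxy)-2,6,6-trimethyl-1,2-bis(trimethylsilyloxy)cyclohexyl]-2-(iodomethylidene)but-3-enal | O=C/C(=C\I)/C=C/[C@@]1(O[Si](C)(C)C)C(C)(C)C[C@H](O[Si](C)(C)C(C)(C)C)C[C@@]1(C)O[Si](C)(C)C | intermediate
30 | (2Z,3E)-4-[(1R,2R,4S)-4-(tert-butyldimethylsilyloxy)-2,6,6-trimethyl-1,2-bis(trimethylsilyloxy)cyclohexyl]-2-(iodomethylidene)but-3-enoic acid | OC(=O)/C(=C\I)/C=C/[C@@]1(O[Si](C)(C)C)C(C)(C)C[C@H](O[Si](C)(C)C(C)(C)C)C[C@@]1(C)O[Si](C)(C)C | intermediate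
31 | (2Z,3E)-2-(iodomethylidene)-4-[(1R,2R,4S)-1,2,4-trihydroxy-2,6,6-trimethylcyclohexyl]but-3-enoic acid | OC(=O)/C(=C\I)/C=C/[C@@]1(O)C(C)(C)C[C@H](O)C[C@@]1(C)O | intermediate
32 | (2Z,6E,8E,10E,12E)-15-[(R)-4-hydroxy-2,6,6-trimethylcyclohex-1-en-1-yl]-6,13-dimethyl-2-{(E)-2-[(1R,2R,4S)-1,2,4-trihydroxy-2,6,6-trimethylcyclohexyl]ethenyl}pentadeca-2,6,8,10,12-pentaene-4,14-diynoic acid (not isolated) | CC1=C(C#C/C(C)=C/C=C/C=C/C=C(C)/C#C/C=C(/C=C/[C@@]2(O)C(C)(C)C[C@H](O)C[C@@]2(C)O)C(=O)O)C(C)(C)C[C@H](O)C1 | intermediate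
33 | target CNP0163979.1, the (Z)-5-ylidene furan-2(5H)-one carrying the (3S,5R,6R)-triol dienyl arm on C3 and the (3'R)-acetylenic tetraene on the ylidene carbon | CC1=C(C#C/C(C)=C/C=C/C=C/C=C(C)/C=C2C=C(/C=C/[C@@]3(O)C(C)(C)C[C@H](O)C[C@@]3(C)O)C(=O)O/2)C(C)(C)C[C@H](O)C1 | target

Total step count: 22 steps. Longest linear sequence: 14 steps (steps 1, 2, 11 to 21 and 22, from actinol).

Steps most likely to fail

Step 18. The alkenylmagnesium reagent may be protonated by the acetylenic C–H of the propargyl alkoxide or homocouple on copper before it adds, and carbometalation by so hindered a nucleophile may stall. The fallback replaces carbometalation by cross-coupling with a silicon-masked iodide; it sets out from 22 and returns at 28. Commercial 3-(trimethylsilyl)prop-2-yn-1-ol is hydrostannated in the syn sense (Bu3SnH, PdCl2(PPh3)2, THF), tin going to the carbinol-proximal carbon, to give (E)-2-(tributylstannyl)-3-(trimethylsilyl)prop-2-en-1-ol F1. Stille coupling of this stannane with 22 (Pd2(dba)3, AsPh3, CuI, DMF, rt) should give (2Z,3E)-4-[(1R,2R,4S)-4-(tert-butyldimethylsilyloxy)-2,6,6-trimethyl-1,2-bis(trimethylsilyloxy)cyclohexyl]-2-[(trimethylsilyl)methylidene]but-3-en-1-ol F2, in which silicon sits cis to the hydroxymethyl group. Iododesilylation with N-iodosuccinimide (MeCN, 2,6-lutidine, 0 °C) proceeds with retention and should deliver 28.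

Step 22. The intermediate ynenoic acid may partition toward 6-endo closure, the terminal alkyne may dimerise oxidatively, or the polyene may isomerise while coupling and cyclisation run together. The fallback separates the two events; it sets out from 31 (with 15) and returns at 33. Esterification of 31 with Me3SiCHN2 in MeOH/toluene gives methyl (2Z,3E)-2-(iodomethylidene)-4-[(1R,2R,4S)-1,2,4-trihydroxy-2,6,6-trimethylcyclohexyl]but-3-enoate F3. Sonogashira coupling with 15 under the step 22 catalysts gives the methyl ester of 32, methyl (2Z)-enynoate F4, which cannot lactonise. Saponification (LiOH, THF/H2O, 0 °C) releases 32, and Ag2CO3 (catalytic, DMF, rt, dark), the known 5-exo-selective catalyst for (Z)-2-en-4-ynoic acids, closes it to 33.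

Step 13. Facial selectivity may erode because the tartrate has to overrule whatever intrinsic bias the ring has, and the tetrasubstituted alkene may react sluggishly. The fallback uses substrate-directed delivery instead of reagent control; it sets out from 17 and returns at 18. Acetylation (Ac2O, pyridine) gives [(R)-4-(tert-butyldimethylsilyloxy)-2,6,6-trimethylcyclohex-1-en-1-yl]methyl acetate F5. Desilylation (HF·pyridine, THF) gives [(R)-4-hydroxy-2,6,6-trimethylcyclohex-1-en-1-yl]methyl acetate F6. Epoxidation with VO(acac)2 and t-BuOOH (CH2Cl2, rt), the oxygen being delivered from the vanadium alkoxide of the homoallylic ring hydroxyl to its own face, should give [(1S,4S,6S)-4-hydroxy-2,2,6-trimethyl-7-oxabicyclo[4.1.0]heptan-1-yl]methyl acetate F7. Resilylation (TBSCl, imidazole, DMF) gives [(1S,4S,6S)-4-(tert-butyldimethylsilyloxy)-2,2,6-trimethyl-7-oxabicyclo[4.1.0]heptan-1-yl]methyl acetate F8, and methanolysis (K2CO3, MeOH, 0 °C) returns 18.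

Further compounds
F1 | step 18 | (E)-2-(tributylstannyl)-3-(trimethylsilyl)prop-2-en-1-ol | OC/C(=C\[Si](C)(C)C)[Sn](CCCC)(CCCC)CCCC
F2 | step 18 | (2Z,3E)-4-[(1R,2R,4S)-4-(tert-butyldimethylsilyloxy)-2,6,6-trimethyl-1,2-bis(trimethylsilyloxy)cyclohexyl]-2-[(trimethylsilyl)methylidene]but-3-en-1-ol | OC/C(=C\[Si](C)(C)C)/C=C/[C@@]1(O[Si](C)(C)C)C(C)(C)C[C@H](O[Si](C)(C)C(C)(C)C)C[C@@]1(C)O[Si](C)(C)C
F3 | step 22 | methyl (2Z,3E)-2-(iodomethylidene)-4-[(1R,2R,4S)-1,2,4-trihydroxy-2,6,6-trimethylcyclohexyl]but-3-enoate | COC(=O)/C(=C\I)/C=C/[C@@]1(O)C(C)(C)C[C@H](O)C[C@@]1(C)O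
F4 | step 22 | methyl ester of 32, methyl (2Z)-enynoate | CC1=C(C#C/C(C)=C/C=C/C=C/C=C(C)/C#C/C=C(/C=C/[C@@]2(O)C(C)(C)C[C@H](O)C[C@@]2(C)O)C(=O)OC)C(C)(C)C[C@H](O)C1
F5 | step 13 | [(R)-4-(tert-butyldimethylsilyloxy)-2,6,6-trimethylcyclohex-1-en-1-yl]methyl acetate | CC1=C(COC(C)=O)C(C)(C)C[C@H](O[Si](C)(C)C(C)(C)C)C1
F6 | step 13 | [(R)-4-hydroxy-2,6,6-trimethylcyclohex-1-en-1-yl]methyl acetate | CC1=C(COC(C)=O)C(C)(C)C[C@H](O)C1
F7 | step 13 | [(1S,4S,6S)-4-hydroxy-2,2,6-trimethyl-7-oxabicyclo[4.1.0]heptan-1-yl]methyl acetate | CC(=O)OC[C@@]1(O2)C(C)(C)C[C@H](O)C[C@@]12C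
F8 | step 13 | [(1S,4S,6S)-4-(tert-butyldimethylsilyloxy)-2,2,6-trimethyl-7-oxabicyclo[4.1.0]heptan-1-yl]methyl acetate | CC(=O)OC[C@@]1(O2)C(C)(C)C[C@H](O[Si](C)(C)C(C)(C)C)C[C@@]12C
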